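**Retrosynthetic overview**
1. The α-methylene-γ-butyrolactone (O8–C12) is closed last by oxidative lactonisation of a C8,C12-diol, after the (2S,3S)-epoxyangelate has been put on O6 by esterification; the epoxy acid comes from angelic acid by Sharpless epoxidation.
2. Key disconnection (C1–C2 and O10–C3 of the furanone in one operation): the furanone-bridged ten-membered carbocycle is unravelled to a seven-membered lactone (oxepan-2-one O6–C1–C10–C9–C8–C7–C6) that carries a (Z)-2-methyl-3-oxobutenyl arm on C6. C-acylation of the ketone enolate (C2) by the lactone carbonyl (C1) with loss of the ring oxygen O6 expands 7 → 10, and C10–OH then closes on C3.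
3. Enabling feature: O6 and C3 sit 1,4-cis across the Z C4=C5 bond, so C2 reaches C1 through a seven-membered transition state, and C10 carries a tertiary OH α to C1 (1,4 to C3) that can close the five-membered furanone.
4. The oxepanone (C6, C7, C8 all-trans) is closed at C7–C8 by an ester-tethered CrCl2 allylation of an aldehyde. The ester joins a hydroxy acid from (R)-lactic acid (C10) with a bis-allylic alcohol from 3-methylbut-2-enal and propyne (C6 by asymmetric alkynylation, Z-iodoalkene by hydroalumination–iodination).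
5. Ring order: oxepan-2-one (step 11) → ten-membered carbocycle and furanone (step 16) → butyrolactone (step 22).

Key step: step 16

Numbering and abbreviations: C1–C15 are the target's carbons in germacrane numbering (C1 furanone C=O, C2=C3 enol ether with the ring oxygen O10 on C3, C4=C5 Z-alkene, C6 ester carbinol, C7, C8 lactone carbinol, C9, C10 quaternary carbon, C11–C13 methylene-lactone carbons) and are used for all intermediates; TBS = tert-butyldimethylsilyl, TMS = trimethylsilyl.

Assumption: in step 5 the (S,S)-ProPhenol–zinc catalyst is taken to attack the enal face that gives the (R)-carbinol; if the sense proved opposite, the (R,R)-ligand would be used and nothing else changes.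

**Step 1**
Reactants: 1 (R)-lactic acid
Product: 2 (2R,5R)-2-tert-butyl-5-methyl-1,3-dioxolan-4-one
Conditions: pivalaldehyde, TsOH·H2O (cat.), H2SO4 (cat.), pentane, reflux (Dean–Stark); recrystallisation
Reagents that add atoms: pivalaldehyde (CC(C)(C)C=O)
Why: Acid-catalysed acetalisation of the α-hydroxy acid should give the cis-dioxolanone as the crystalline thermodynamic isomer, which stores the lactate stereocentre in the acetal carbon (self-regeneration of stereocentres).

**Step 2**
Reactants: 2 (2R,5R)-2-tert-butyl-5-methyl-1,3-dioxolan-4-one; 3 allyl bromide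
Product: 4 (2R,5S)-2-tert-butyl-5-methyl-5-(prop-2-en-1-yl)-1,3-dioxolan-4-one
Conditions: LiN(iPr)2, THF, −78 °C; then 3, −78 → −30 °C
Reagents that add atoms: none
Why: Dioxolanone enolate alkylation should occur on the face opposite the tert-butyl group, so the allyl group takes the place of the former hydrogen and sets the quaternary C10.

**Step 3**
Reactants: 4 (2R,5S)-2-tert-butyl-5-methyl-5-(prop-2-en-1-yl)-1,3-dioxolan-4-one
Product: 6 methyl (2S)-2-hydroxy-4,4-dimethoxy-2-methylbutanoate, via dioxolanone aldehyde 5 (not isolated)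
Conditions: O3, CH2Cl2/MeOH, −78 °C; Me2S; then HC(OMe)3, TsOH·H2O (cat.), MeOH, 40 °C
Reagents that add atoms: ozone ([O-][O+]=O); methanol (CO); trimethyl orthoformate (COC(OC)OC)
Why: Ozonolysis cuts the terminal alkene to the C8 aldehyde, and acid in methanol with the orthoformate should turn it into the dimethyl acetal while the acylal ring is methanolysed to the methyl ester with loss of pivalaldehyde, C10 being untouched.

**Step 4**
Reactants: 6 methyl (2S)-2-hydroxy-4,4-dimethoxy-2-methylbutanoate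
Product: 7 (2S)-2-hydroxy-4,4-dimethoxy-2-methylbutanoic acid
Conditions: LiOH·H2O, THF/H2O, 0 °C → rt; then 1 M HCl to pH 4, 0 °C
Reagents that add atoms: lithium hydroxide ([Li+].[OH-])
Why: Ester saponification; the acetal is stable to base and should survive the brief cold acidification.

**Step 5**
Reactants: 8 3-methylbut-2-enal; 9 propyne
Product: 10 (4R)-6-methylhept-5-en-2-yn-4-ol
Conditions: (S,S)-ProPhenol [2,6-bis{[(S)-2-(hydroxydiphenylmethyl)pyrrolidin-1-yl]methyl}-4-methylphenol] (20 mol%), Me2Zn (3 equiv), 9 (excess), Ph3PO (40 mol%), toluene, 0 °C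
Reagents that add atoms: none
Why: Catalytic enantioselective alkynylation of the enal by a dinuclear zinc alkynylide; the chiral pocket of the ligand selects one aldehyde face and sets C6.

**Step 6**
Reactants: 10 (4R)-6-methylhept-5-en-2-yn-4-ol
Product: 11 (2Z,4R)-2-iodo-6-methylhepta-2,5-dien-4-ol
Conditions: NaAlH2(OCH2CH2OMe)2, THF, 0 °C → rt; then I2, THF, −78 °C
Reagents that add atoms: iodine (II)
Why: Alkoxide-directed trans-hydroalumination of the propargylic alcohol places aluminium on the distal carbon, and iodinolysis with retention should give the Z-iodoalkene (iodine cis to the carbinol) without touching the trisubstituted alkene.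

**Step 7**
Reactants: 7 (2S)-2-hydroxy-4,4-dimethoxy-2-methylbutanoic acid; 11 (2Z,4R)-2-iodo-6-methylhepta-2,5-dien-4-ol
Product: 12 (2Z,4R)-2-iodo-6-methylhepta-2,5-dien-4-yl (2S)-2-hydroxy-4,4-dimethoxy-2-methylbutanoate
Conditions: 2,4,6-Cl3C6H2COCl, Et3N, THF, rt; then 11, 4-(dimethylamino)pyridine, toluene, rt
Reagents that add atoms: none
Why: Yamaguchi esterification through the mixed anhydride acylates the secondary alcohol with retention at C6; the tertiary α-hydroxyl is too hindered to compete.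

**Step 8**
Reactants: 12 (2Z,4R)-2-iodo-6-methylhepta-2,5-dien-4-yl (2S)-2-hydroxy-4,4-dimethoxy-2-methylbutanoate
Product: 13 (2Z,4R,5E)-7-hydroxy-2-iodo-6-methylhepta-2,5-dien-4-yl (2S)-2-hydroxy-4,4-dimethoxy-2-methylbutanoate
Conditions: SeO2 (0.5 equiv), anhydrous t-BuOOH (3 equiv), CH2Cl2, 0 °C → rt
Reagents that add atoms: tert-butyl hydroperoxide (CC(C)(C)OO)
Why: SeO2 allylic oxidation (ene reaction then 2,3-shift) should hydroxylate the E-methyl group of the trisubstituted alkene selectively, the iodoalkene being deactivated.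

**Step 9**
Reactants: 13 (2Z,4R,5E)-7-hydroxy-2-iodo-6-methylhepta-2,5-dien-4-yl (2S)-2-hydroxy-4,4-dimethoxy-2-methylbutanoate
Product: 14 (2Z,4R,5E)-7-bromo-2-iodo-6-methylhepta-2,5-dien-4-yl (2S)-2-hydroxy-4,4-dimethoxy-2-methylbutanoate
Conditions: NBS, Me2S, CH2Cl2, −30 → 0 °C
Reagents that add atoms: N-bromosuccinimide (O=C1CCC(=O)N1Br)
Why: Corey–Kim bromination converts only the primary allylic alcohol into the bromide under neutral conditions; the tertiary alcohol and the acetal are inert.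

**Step 10**
Reactants: 14 (2Z,4R,5E)-7-bromo-2-iodo-6-methylhepta-2,5-dien-4-yl (2S)-2-hydroxy-4,4-dimethoxy-2-methylbutanoate
Product: 15 (2Z,4R,5E)-7-bromo-2-iodo-6-methylhepta-2,5-dien-4-yl (2S)-2-hydroxy-2-methyl-4-oxobutanoate
Conditions: LiBF4, MeCN/H2O (50:1), rt
Reagents that add atoms: water (O)
Why: Mild Lewis-acid-assisted acetal hydrolysis should free the C8 aldehyde without ionising the allylic bromide or the bis-allylic ester.

**Step 11**
Reactants: 15 (2Z,4R,5E)-7-bromo-2-iodo-6-methylhepta-2,5-dien-4-yl (2S)-2-hydroxy-2-methyl-4-oxobutanoate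
Product: 16 (3S,5S,6R,7R)-3,5-dihydroxy-7-[(1Z)-2-iodoprop-1-en-1-yl]-3-methyl-6-(prop-1-en-2-yl)oxepan-2-one
Conditions: CrCl2 (6 equiv), THF, rt, slow addition of 15 (final 0.005 M)
Reagents that add atoms: none
Why: Nozaki–Hiyama allylation: the allylchromium formed from the bromide should add through C7 to the tethered aldehyde in a chair Zimmerman–Traxler transition state (C7/C8 anti, so isopropenyl trans to OH on the new oxepanone), while 1,3-allylic strain with the Z-methyl on C11 keeps H6 in the alkene plane so that the aldehyde, tethered through O6, attacks from the O6 face and the C6 arm ends trans to the isopropenyl group.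

**Step 12**
Reactants: 16 (3S,5S,6R,7R)-3,5-dihydroxy-7-[(1Z)-2-iodoprop-1-en-1-yl]-3-methyl-6-(prop-1-en-2-yl)oxepan-2-one
Product: 17 (3S,5S,6S,7R)-5-(TBSO)-3-hydroxy-7-[(1Z)-2-iodoprop-1-en-1-yl]-3-methyl-6-(prop-1-en-2-yl)oxepan-2-one
Conditions: TBSOTf (1.1 equiv), 2,6-lutidine, CH2Cl2, −78 °C (crude 16 used at once)
Reagents that add atoms: tert-butyldimethylsilyl trifluoromethanesulfonate (CC(C)(C)[Si](C)(C)OS(=O)(=O)C(F)(F)F)
Why: Silyl ether formation at the secondary C8–OH (the tertiary OH is too hindered at −78 °C) blocks acyl transfer from O6 to O8, which would give the five-membered lactone.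

**Step 13**
Reactants: 17 (3S,5S,6S,7R)-5-(TBSO)-3-hydroxy-7-[(1Z)-2-iodoprop-1-en-1-yl]-3-methyl-6-(prop-1-en-2-yl)oxepan-2-one
Product: 18 (3S,5S,6S,7R)-5-(TBSO)-3-hydroxy-6-(3-hydroxyprop-1-en-2-yl)-7-[(1Z)-2-iodoprop-1-en-1-yl]-3-methyloxepan-2-one
Conditions: SeO2 (0.5 equiv), anhydrous t-BuOOH, CH2Cl2, rt
Reagents that add atoms: tert-butyl hydroperoxide (CC(C)(C)OO)
Why: SeO2 allylic oxidation of the 1,1-disubstituted alkene should take place at the methyl group (CH3 preferred over the allylic CH) and so brings in the C12 oxygen.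

**Step 14**
Reactants: 18 (3S,5S,6S,7R)-5-(TBSO)-3-hydroxy-6-(3-hydroxyprop-1-en-2-yl)-7-[(1Z)-2-iodoprop-1-en-1-yl]-3-methyloxepan-2-one; 19 tributyl(1-ethoxyvinyl)stannane
Product: 21 (3S,5S,6S,7S)-5-(TBSO)-3-hydroxy-6-(3-hydroxyprop-1-en-2-yl)-3-methyl-7-[(1Z)-2-methyl-3-oxobut-1-en-1-yl]oxepan-2-one, via enol ether 20 (not isolated)
Conditions: Pd2(dba)3 (5 mol%), AsPh3, N-methylpyrrolidone, rt; then 1 M HCl, THF, 0 °C
Reagents that add atoms: water (O)
Why: Stille coupling of the vinyl iodide with the acyl-anion equivalent proceeds with retention of the Z geometry, and brief hydrolysis of the enol ether should give the methyl ketone (C2, C3).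

**Step 15**
Reactants: 21 (3S,5S,6S,7S)-5-(TBSO)-3-hydroxy-6-(3-hydroxyprop-1-en-2-yl)-3-methyl-7-[(1Z)-2-methyl-3-oxobut-1-en-1-yl]oxepan-2-one
Product: 23 (3S,5S,6S,7S)-5-(TBSO)-6-[3-(TBSO)prop-1-en-2-yl]-3-methyl-7-[(1Z)-2-methyl-3-oxobut-1-en-1-yl]-3-(TMSO)oxepan-2-one, via mono-TBS ether 22 (not isolated)
Conditions: TBSCl, imidazole, DMF, 0 °C; then 1-(trimethylsilyl)imidazole, rt
Reagents that add atoms: tert-butyldimethylsilyl chloride (CC(C)(C)[Si](C)(C)Cl); 1-(trimethylsilyl)imidazole (C[Si](C)(C)n1ccnc1)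
Why: Silyl ether formation in order of hindrance (primary allylic OH with TBSCl, then the tertiary OH with the small TMS donor) under conditions too weakly basic to enolise the ketone.

**Step 16**
Reactants: 23 (3S,5S,6S,7S)-5-(TBSO)-6-[3-(TBSO)prop-1-en-2-yl]-3-methyl-7-[(1Z)-2-methyl-3-oxobut-1-en-1-yl]-3-(TMSO)oxepan-2-one
Product: 26 (4Z,6S,7S,8S,10S)-3,10-epoxy-6-hydroxy-8,12-bis(TBSO)germacra-2,4,11(13)-trien-1-one, via silyloxy diketone 24 (not isolated), via hydroxy diketone 25 (not isolated)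
Conditions: LiN(SiMe3)2 (2.3 equiv), THF, −78 → −20 °C; AcOH (2.5 equiv), −78 °C; then TsOH·H2O (0.1 equiv), CH2Cl2/MeOH (10:1), 0 °C → rt
Reagents that add atoms: none
Why: Proposed new method: kinetic deprotonation of the methyl ketone gives the cross-conjugated lithium enolate (C2), which the Z C4=C5 bond holds 1,4-cis to the lactone oxygen so that it attacks the lactone carbonyl C1 through a seven-membered transition state (7-exo-trig); collapse of the bridged 11-oxabicyclo[4.4.1] tetrahedral intermediate expels the C6 alkoxide, so the C1–C2 bond forms while the oxepanone expands to the ten-membered carbocycle, driven by formation of the lithium 1,3-diketonate. The closest known reaction types are the Baker–Venkataraman O-to-C acyl transfer (intramolecular Claisen condensation of a ketone enolate with a neighbouring ester) and the acid-catalysed cyclodehydration of 1-hydroxy-2,4-diketones to 3(2H)-furanones; new here is that the ester is a lactone whose ring oxygen is the leaving group, which makes the acyl transfer a 7 → 10 ring expansion. In the acid stage the TMS ether is cleaved, the tertiary C10–OH adds to the C3 carbonyl (5-exo-trig) and loss of water gives the bridging furanone with the O10–C3 bond. No stereocentre is created: C6, C7, C8 and C10 are carried unchanged (the C6–O bond is broken at the acyl carbon, not at C6), and the Z alkene cannot isomerise through the cross-conjugated enolate. The step needs deprotonation at C2 rather than at C6–H, C- rather than O-acylation, and ring closure by O10 rather than by the freed O6: the first should follow from the hindered base at −78 °C, the second from the seven- versus nine-membered transition state, and the third because only O10 gives an unstrained endocyclic vinylogous ester under reversible ketalisation, whereas closure by O6 would force a planar 2-alkylidene-2,5-dihydrofuran across the ten-membered ring.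

**Step 17**
Reactants: 27 angelic acid
Product: 28 (Z)-2-methylbut-2-en-1-ol
Conditions: LiAlH4, Et2O, 0 °C → rt
Reagents that add atoms: none
Why: Hydride reduction of the acid to the allylic alcohol, which should leave the Z geometry intact.

**Step 18**
Reactants: 28 (Z)-2-methylbut-2-en-1-ol
Product: 29 [(2R,3S)-2,3-dimethyloxiran-2-yl]methanol
Conditions: Ti(OiPr)4, D-(−)-diethyl tartrate, t-BuOOH, 4 Å molecular sieves, CH2Cl2, −20 °C
Reagents that add atoms: tert-butyl hydroperoxide (CC(C)(C)OO)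
Why: Sharpless asymmetric epoxidation; the D-(−)-tartrate complex should deliver oxygen to the alkene face that gives the (2R,3S)-epoxide, and syn addition keeps the two methyl groups trans.

**Step 19**
Reactants: 29 [(2R,3S)-2,3-dimethyloxiran-2-yl]methanol
Product: 30 (2S,3S)-2,3-dimethyloxirane-2-carboxylic acid
Conditions: RuCl3·xH2O (cat.), NaIO4, MeCN/CCl4/H2O, 0 °C → rt
Reagents that add atoms: water (O)
Why: Catalytic ruthenium tetroxide oxidation of the primary alcohol to the acid; the epoxide and both stereocentres are not involved.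

**Step 20**
Reactants: 26 (4Z,6S,7S,8S,10S)-3,10-epoxy-6-hydroxy-8,12-bis(TBSO)germacra-2,4,11(13)-trien-1-one; 30 (2S,3S)-2,3-dimethyloxirane-2-carboxylic acid
Product: 31 (4Z,6S,7S,8S,10S)-3,10-epoxy-8,12-bis(TBSO)-1-oxogermacra-2,4,11(13)-trien-6-yl (2S,3S)-2,3-dimethyloxirane-2-carboxylate
Conditions: 30, 2,4,6-Cl3C6H2COCl, Et3N, THF, rt; then 26, 4-(dimethylamino)pyridine, toluene, rt → 40 °C
Reagents that add atoms: none
Why: Yamaguchi esterification of the allylic C6–OH with retention at C6; the epoxy acid has no enolisable centre and cannot epimerise.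

**Step 21**
Reactants: 31 (4Z,6S,7S,8S,10S)-3,10-epoxy-8,12-bis(TBSO)-1-oxogermacra-2,4,11(13)-trien-6-yl (2S,3S)-2,3-dimethyloxirane-2-carboxylate
Product: 32 (4Z,6S,7R,8S,10S)-3,10-epoxy-8,12-dihydroxy-1-oxogermacra-2,4,11(13)-trien-6-yl (2S,3S)-2,3-dimethyloxirane-2-carboxylate
Conditions: HF·pyridine, pyridine, THF, 0 °C → rt
Reagents that add atoms: none
Why: Buffered fluoride desilylation should cleave both TBS ethers while avoiding the basic conditions that would move the acyl group from O6 to O8.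

**Step 22**
Reactants: 32 (4Z,6S,7R,8S,10S)-3,10-epoxy-8,12-dihydroxy-1-oxogermacra-2,4,11(13)-trien-6-yl (2S,3S)-2,3-dimethyloxirane-2-carboxylate
Product: 34 CNP0258430.1 (target), via enal 33 (not isolated)
Conditions: TEMPO (2,2,6,6-tetramethylpiperidin-1-oxyl, 20 mol%), PhI(OAc)2 (3 equiv), CH2Cl2, rt
Reagents that add atoms: none
Why: Oxidative lactonisation: the oxoammonium oxidant should oxidise the primary allylic alcohol selectively to the enal, C8–OH closes to the five-membered lactol and this is oxidised on to the α-methylene lactone with C8 unchanged.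

**Compound list**
1 | (R)-lactic acid | C[C@@H](O)C(=O)O | starting material
2 | (2R,5R)-2-tert-butyl-5-methyl-1,3-dioxolan-4-one | C[C@H]1O[C@@H](C(C)(C)C)OC1=O | intermediate
3 | allyl bromide | C=CCBr | starting material
4 | (2R,5S)-2-tert-butyl-5-methyl-5-(prop-2-en-1-yl)-1,3-dioxolan-4-one | C=CC[C@]1(C)O[C@@H](C(C)(C)C)OC1=O | intermediate
5 | 2-[(2R,4S)-2-tert-butyl-4-methyl-5-oxo-1,3-dioxolan-4-yl]acetaldehyde | O=CC[C@]1(C)O[C@@H](C(C)(C)C)OC1=O | intermediate
6 | methyl (2S)-2-hydroxy-4,4-dimethoxy-2-methylbutanoate | COC(OC)C[C@](C)(O)C(=O)OC | intermediate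
7 | (2S)-2-hydroxy-4,4-dimethoxy-2-methylbutanoic acid | COC(OC)C[C@](C)(O)C(=O)O | intermediate
8 | 3-methylbut-2-enal | CC(C)=CC=O | starting material
9 | propyne | CC#C | starting material
10 | (4R)-6-methylhept-5-en-2-yn-4-ol | CC#C[C@H](O)C=C(C)C | intermediate
11 | (2Z,4R)-2-iodo-6-methylhepta-2,5-dien-4-ol | C/C(I)=C/[C@H](O)C=C(C)C | intermediate
12 | (2Z,4R)-2-iodo-6-methylhepta-2,5-dien-4-yl (2S)-2-hydroxy-4,4-dimethoxy-2-methylbutanoate | COC(OC)C[C@](C)(O)C(=O)O[C@@H](/C=C(/C)I)C=C(C)C | intermediate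
13 | (2Z,4R,5E)-7-hydroxy-2-iodo-6-methylhepta-2,5-dien-4-yl (2S)-2-hydroxy-4,4-dimethoxy-2-methylbutanoate | COC(OC)C[C@](C)(O)C(=O)O[C@@H](/C=C(/C)I)/C=C(\C)CO | intermediate
14 | (2Z,4R,5E)-7-bromo-2-iodo-6-methylhepta-2,5-dien-4-yl (2S)-2-hydroxy-4,4-dimethoxy-2-methylbutanoate | COC(OC)C[C@](C)(O)C(=O)O[C@@H](/C=C(/C)I)/C=C(\C)CBr | intermediate
15 | (2Z,4R,5E)-7-bromo-2-iodo-6-methylhepta-2,5-dien-4-yl (2S)-2-hydroxy-2-methyl-4-oxobutanoate | O=CC[C@](C)(O)C(=O)O[C@@H](/C=C(/C)I)/C=C(\C)CBr | intermediate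
16 | (3S,5S,6R,7R)-3,5-dihydroxy-7-[(1Z)-2-iodoprop-1-en-1-yl]-3-methyl-6-(prop-1-en-2-yl)oxepan-2-one | O=C1O[C@@H](/C=C(/C)I)[C@H](C(C)=C)[C@@H](O)C[C@]1(C)O | intermediate
17 | (3S,5S,6S,7R)-5-[(tert-butyldimethylsilyl)oxy]-3-hydroxy-7-[(1Z)-2-iodoprop-1-en-1-yl]-3-methyl-6-(prop-1-en-2-yl)oxepan-2-one | O=C1O[C@@H](/C=C(/C)I)[C@H](C(C)=C)[C@@H](O[Si](C)(C)C(C)(C)C)C[C@]1(C)O | intermediate
18 | (3S,5S,6S,7R)-5-[(tert-butyldimethylsilyl)oxy]-3-hydroxy-6-(3-hydroxyprop-1-en-2-yl)-7-[(1Z)-2-iodoprop-1-en-1-yl]-3-methyloxepan-2-one | O=C1O[C@@H](/C=C(/C)I)[C@H](C(CO)=C)[C@@H](O[Si](C)(C)C(C)(C)C)C[C@]1(C)O | intermediate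
19 | tributyl(1-ethoxyvinyl)stannane | CCCC[Sn](CCCC)(CCCC)C(=C)OCC | starting material
20 | (3S,5S,6S,7S)-5-[(tert-butyldimethylsilyl)oxy]-7-[(1Z)-3-ethoxy-2-methylbuta-1,3-dien-1-yl]-3-hydroxy-6-(3-hydroxyprop-1-en-2-yl)-3-methyloxepan-2-one | O=C1O[C@@H](/C=C(/C)C(=C)OCC)[C@H](C(CO)=C)[C@@H](O[Si](C)(C)C(C)(C)C)C[C@]1(C)O | intermediate
21 | (3S,5S,6S,7S)-5-[(tert-butyldimethylsilyl)oxy]-3-hydroxy-6-(3-hydroxyprop-1-en-2-yl)-3-methyl-7-[(1Z)-2-methyl-3-oxobut-1-en-1-yl]oxepan-2-one | O=C1O[C@@H](/C=C(/C)C(C)=O)[C@H](C(CO)=C)[C@@H](O[Si](C)(C)C(C)(C)C)C[C@]1(C)O | intermediate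
22 | (3S,5S,6S,7S)-5-[(tert-butyldimethylsilyl)oxy]-6-{3-[(tert-butyldimethylsilyl)oxy]prop-1-en-2-yl}-3-hydroxy-3-methyl-7-[(1Z)-2-methyl-3-oxobut-1-en-1-yl]oxepan-2-one | O=C1O[C@@H](/C=C(/C)C(C)=O)[C@H](C(CO[Si](C)(C)C(C)(C)C)=C)[C@@H](O[Si](C)(C)C(C)(C)C)C[C@]1(C)O | intermediate
23 | (3S,5S,6S,7S)-5-[(tert-butyldimethylsilyl)oxy]-6-{3-[(tert-butyldimethylsilyl)oxy]prop-1-en-2-yl}-3-methyl-7-[(1Z)-2-methyl-3-oxobut-1-en-1-yl]-3-[(trimethylsilyl)oxy]oxepan-2-one | O=C1O[C@@H](/C=C(/C)C(C)=O)[C@H](C(CO[Si](C)(C)C(C)(C)C)=C)[C@@H](O[Si](C)(C)C(C)(C)C)C[C@]1(C)O[Si](C)(C)C | intermediate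
24 | (4Z,6S,7S,8S,10S)-8-[(tert-butyldimethylsilyl)oxy]-7-{3-[(tert-butyldimethylsilyl)oxy]prop-1-en-2-yl}-6-hydroxy-4,10-dimethyl-10-[(trimethylsilyl)oxy]cyclodec-4-ene-1,3-dione | O=C1CC(=O)/C(C)=C\[C@H](O)[C@H](C(CO[Si](C)(C)C(C)(C)C)=C)[C@@H](O[Si](C)(C)C(C)(C)C)C[C@]1(C)O[Si](C)(C)C | intermediate
25 | (4Z,6S,7S,8S,10S)-8-[(tert-butyldimethylsilyl)oxy]-7-{3-[(tert-butyldimethylsilyl)oxy]prop-1-en-2-yl}-6,10-dihydroxy-4,10-dimethylcyclodec-4-ene-1,3-dione | O=C1CC(=O)/C(C)=C\[C@H](O)[C@H](C(CO[Si](C)(C)C(C)(C)C)=C)[C@@H](O[Si](C)(C)C(C)(C)C)C[C@]1(C)O | intermediate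
26 | (4Z,6S,7S,8S,10S)-3,10-epoxy-6-hydroxy-8,12-bis[(tert-butyldimethylsilyl)oxy]germacra-2,4,11(13)-trien-1-one (ten-membered carbocycle bridged by O between C3 and C10) | O=C1C=C2/C(C)=C\[C@H](O)[C@H](C(CO[Si](C)(C)C(C)(C)C)=C)[C@@H](O[Si](C)(C)C(C)(C)C)C[C@]1(C)O2 | intermediate
27 | angelic acid, (Z)-2-methylbut-2-enoic acid | C/C=C(/C)C(=O)O | starting material
28 | (Z)-2-methylbut-2-en-1-ol | C/C=C(/C)CO | intermediate
29 | [(2R,3S)-2,3-dimethyloxiran-2-yl]methanol | OC[C@@]1(C)O[C@H]1C | intermediate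
30 | (2S,3S)-2,3-dimethyloxirane-2-carboxylic acid | OC(=O)[C@@]1(C)O[C@H]1C | intermediate
31 | (4Z,6S,7S,8S,10S)-3,10-epoxy-8,12-bis[(tert-butyldimethylsilyl)oxy]-1-oxogermacra-2,4,11(13)-trien-6-yl (2S,3S)-2,3-dimethyloxirane-2-carboxylate | O=C1C=C2/C(C)=C\[C@H](OC(=O)[C@@]3(C)O[C@H]3C)[C@H](C(CO[Si](C)(C)C(C)(C)C)=C)[C@@H](O[Si](C)(C)C(C)(C)C)C[C@]1(C)O2 | intermediate
32 | (4Z,6S,7R,8S,10S)-3,10-epoxy-8,12-dihydroxy-1-oxogermacra-2,4,11(13)-trien-6-yl (2S,3S)-2,3-dimethyloxirane-2-carboxylate | O=C1C=C2/C(C)=C\[C@H](OC(=O)[C@@]3(C)O[C@H]3C)[C@H](C(CO)=C)[C@@H](O)C[C@]1(C)O2 | intermediate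
33 | (4Z,6S,7R,8S,10S)-3,10-epoxy-8-hydroxy-1,12-dioxogermacra-2,4,11(13)-trien-6-yl (2S,3S)-2,3-dimethyloxirane-2-carboxylate | O=C1C=C2/C(C)=C\[C@H](OC(=O)[C@@]3(C)O[C@H]3C)[C@H](C(C=O)=C)[C@@H](O)C[C@]1(C)O2 | intermediate
34 | CNP0258430.1, (4Z,6S,7R,8S,10S)-3,10-epoxy-1-oxogermacra-2,4,11(13)-trien-8,12-olid-6-yl (2S,3S)-2,3-dimethyloxirane-2-carboxylate | C=C1C(=O)O[C@H]2C[C@]3(C)OC(=CC3=O)/C(C)=C\[C@H](OC(=O)[C@@]3(C)O[C@H]3C)[C@H]12 | target

**Totals**
Total step count: 22. Longest linear sequence: 17 steps (steps 1–4, 7–16, 20–22).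

**Steps most likely to fail**

1. Step 16 (carries the label Proposed new method). What may go wrong: proton exchange and reversal of the tetrahedral intermediate instead of C-acylation, or ring closure of the freed C6 hydroxyl on C3 in the acid stage. Fallback with known chemistry, setting out from 18 and coming back at 26: the Stille coupling of step 14 is stopped at the enol ether 20, which is brominated with NBS in THF/H2O at −78 °C to the bromomethyl ketone F1. Silylation as in step 15 gives the bis-silylated bromo ketone F2. SmI2 (divalent samarium, 2.2 equiv, THF, −78 °C) then generates the C2 samarium enolate without base (Reformatsky-type). Its intramolecular nucleophilic acyl substitution on the lactone carbonyl, the samarium-mediated ring-enlarging acyl substitution known for halo-substituted lactones, gives diketone 24 after protonation, and acid treatment as in step 16 returns to 26.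

2. Step 11. What may go wrong: intermolecular coupling or simple reduction of the allylchromium species, attack on the wrong alkene face in the seven-membered closure, or acyl shift of the new C8 alkoxide to the five-membered lactone. Fallback setting out from 12 and coming back at 16: hydrolysis of the acetal of 12 (LiBF4, wet MeCN) gives the aldehyde F3, which still carries the isopropylidene group. A Me2AlCl-promoted type 1 intramolecular carbonyl-ene reaction (CH2Cl2, −78 °C) then forms the same C7–C8 bond with hydrogen transfer from a methyl group of the isopropylidene unit. This gives 16 directly and makes steps 8–10 unnecessary.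

3. Step 20. What may go wrong: slow acylation of the hindered secondary alcohol on the macrocycle and decomposition of the activated epoxy acid. Fallback setting out from 23 and 30 and coming back at 31: 30 is converted with 1-chloro-N,N,2-trimethylprop-1-en-1-amine into the acid chloride F4. In the ring expansion of step 16 the lithium alkoxide released at C6 is acylated in the same flask with F4 at −78 °C (the lithium diketonate is far less nucleophilic) to give the acylated diketone F5. The acid stage then closes the furanone to 31, so the free C6 hydroxyl is never present.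

**Further compounds**
F1 | step 16 | (3S,5S,6S,7S)-7-[(1Z)-4-bromo-2-methyl-3-oxobut-1-en-1-yl]-5-[(tert-butyldimethylsilyl)oxy]-3-hydroxy-6-(3-hydroxyprop-1-en-2-yl)-3-methyloxepan-2-one | O=C1O[C@@H](/C=C(/C)C(=O)CBr)[C@H](C(CO)=C)[C@@H](O[Si](C)(C)C(C)(C)C)C[C@]1(C)O
F2 | step 16 | (3S,5S,6S,7S)-7-[(1Z)-4-bromo-2-methyl-3-oxobut-1-en-1-yl]-5-[(tert-butyldimethylsilyl)oxy]-6-{3-[(tert-butyldimethylsilyl)oxy]prop-1-en-2-yl}-3-methyl-3-[(trimethylsilyl)oxy]oxepan-2-one | O=C1O[C@@H](/C=C(/C)C(=O)CBr)[C@H](C(CO[Si](C)(C)C(C)(C)C)=C)[C@@H](O[Si](C)(C)C(C)(C)C)C[C@]1(C)O[Si](C)(C)C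
F3 | step 11 | (2Z,4R)-2-iodo-6-methylhepta-2,5-dien-4-yl (2S)-2-hydroxy-2-methyl-4-oxobutanoate | O=CC[C@](C)(O)C(=O)O[C@@H](/C=C(/C)I)C=C(C)C
F4 | step 20 | (2S,3S)-2,3-dimethyloxirane-2-carbonyl chloride | ClC(=O)[C@@]1(C)O[C@H]1C
F5 | step 20 | (4Z,6S,7S,8S,10S)-8-[(tert-butyldimethylsilyl)oxy]-7-{3-[(tert-butyldimethylsilyl)oxy]prop-1-en-2-yl}-4,10-dimethyl-1,3-dioxo-10-[(trimethylsilyl)oxy]cyclodec-4-en-6-yl (2S,3S)-2,3-dimethyloxirane-2-carboxylate | O=C1CC(=O)/C(C)=C\[C@H](OC(=O)[C@@]2(C)O[C@H]2C)[C@H](C(CO[Si](C)(C)C(C)(C)C)=C)[C@@H](O[Si](C)(C)C(C)(C)C)C[C@]1(C)O[Si](C)(C)C
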